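Readings and results are calculated for substances that don't exist; noise was put on by code.

The closed, stirred vessel is the amber flask itself, followed up to its last reading and asked about at 4.0 d.

| setting | amber | red | flask |
|---|---|---|---|
| substrate | 0.10 M | 0.050 M | 0.10 M |
| reagent | 2.5 equiv | 2.5 equiv | 2.50 equiv |
| catalyst | 0.05 mol% | 0.05 mol% | 0.05 mol% |
| temperature | 60 °C | 55 °C | 60 °C |
| remark | the very flask that is asked about, followed so far | run made earlier |  |
| time |  |  | 4.0 d |

amber run (percent of the substrate charged): time / d: product / % = 0.250: 20; 0.417: 21; 0.625: 23; 0.833: 24; 1.25: 27; 2.00: 25; 3.00: 32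

red run (percent of the substrate charged): time / h: product / % = 6.00: 5; 15.0: 10; 20.0: 16; 30.0: 15; 40.0: 19; 50.0: 18

(readings scatter by 2 percentage points)

1. product, in percent of the substrate first charged, at 4.0 d
2. the option that brings most further product ("none" if no option brings more than 2 percentage points) (autumn / midnight / spring / winter / summer / none)
3. product present, with what was taken out counted in, in percent of the substrate first charged, after autumn
4. product present, with what was taken out counted in, in percent of the substrate first charged, after spring

- autumn: at 4.0 d take out 90% of the product then present, then wait 50 h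
- midnight: at 4.0 d raise the temperature by 25 K, then wait 50 h
- spring: change nothing and wait 50 h more
- winter: at 4.0 d add reagent, 100% of the amount charged, then wait 50 h
- summer: at 4.0 d add catalyst, 100% of the amount charged, then wait 50 h

- what is taken out of product is counted as made
- additions bring no volume worth counting

My own reckoning uses the rate alone.

1. Replace the product curve by its mean rate r: the gain between two amber readings per unit time, as a fraction of the substrate charged. Up to the first reading, r is 0.800 d⁻¹.

2. From there to 1.25 d, r reads 0.0700 d⁻¹, a fall by a factor of 11.4. From 1.25 d to 3.00 d it reads 0.0286 d⁻¹, a further factor of 2.45. These are readings, each end carrying a scatter of 2 percentage points, and they do not name the brake.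

3. Take the later fall as exponential. The slowing time τ, in which the rate shrinks by a factor e, is then 1.53 d. A rate r decaying this way still has R = rτ of product to give.

4. Carried forward to 4.0 d, r is 0.00842 d⁻¹, so R is 1.3 points. My estimate for the amber flask at that time is 33.2%. Waiting 50 h more yields 0.96 points, less than the margin of 2 points, which gives 34.2%. The rates do not rank the other options.

5. The forecast reads the tail differently: the product “creeps up linearly”. It gives 34% (30% to 38%), 40% after spring (35% to 45%), 41% after autumn (36% to 52%), and midnight as the best option. My reckoning parts from it on the tail, a falling rate against a steady one.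

    substrate + catalyst ⇌ catalyst + intermediate (K = 8.20, k = 10.7 L mol⁻¹ s⁻¹, Ea = 60.0 kJ mol⁻¹, ΔH = 19.0 kJ mol⁻¹)
    reagent + catalyst + intermediate → catalyst + product (k = 3.70 L² mol⁻² s⁻¹, Ea = 46.0 kJ mol⁻¹)
    2 reagent → homo dimer (k = 6.25 × 10⁻⁴ L mol⁻¹ s⁻¹, Ea = 81.0 kJ mol⁻¹)
    (constants at 60 °C)

The flask holds 31.5% at 4.0 d. Spring adds 0.14 points, against the 0.96 points reckoned from τ. Winter brings most, 25 points; reagent, the limiting reagent, has 0.0668% of its charge free at 4.00 d. The red run differs from the flask in substrate and temperature, so τ is merely borrowed there, untested. Its readings at 30.0 h and 50.0 h give r = 0.0360 d⁻¹, and R = rτ, carried from its last reading to 4.0 d, gives a gain of 3 points. Without the scatter, the red run goes from 17.2% at its last reading to 20.0% at 4.0 d. Left until 40.0 d, the flask's product moves a further 0.17 points.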